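**Assumption:** Flavan numbering is used (O1, C2, C3, C4, C4a–C8a for rings C and A; C1'–C6' for ring B; ring D is the dimethylpyran fused at C4'–C5'); read from the SMILES, C2 is R.

**Corrections and redesign:**
- Ring B of the target has five contiguous substituents, not four. The C5' carbon of ring D is the fifth and is added after the cycloaddition.
- The Z dienol ether is the isomer with the alkyl chain turned outward, so it is the reactive one; the E isomer is the unproductive one.
- The acetal on O7 is replaced by a triisopropylsilyl ether and O3' is later capped as a silyl ether. A closing acid treatment would endanger the ortho-prenylphenol, the chromene and the C2–O1 bond.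
- The labile aryl trimethylsilyl ethers are cleaved in the work-up of the key step.

## Structural features

The target is a flavan: ring A is fused to the dihydropyran ring C, and C2 of ring C carries ring B, which is itself fused through C4'–C5' to a 2,2-dimethyl-2H-pyran, ring D. Ring A bears one phenol at C7; ring B is pentasubstituted, with C1' (the link to C2), the prenyl group at C2', a free phenol at C3', the ring D oxygen at C4' and the ring D vinyl carbon at C5' in unbroken sequence, so that only C6' carries hydrogen. The single stereocentre is C2 (R), a benzylic ether carbon with no stereogenic neighbour, so its configuration must come entirely from a reagent or catalyst. The fragile groups are the prenyl alkene lying ortho to a free phenol (acid closes it to a chroman), the styrenic double bond of ring D, and the C2–O1 bond, which is benzylic and para to O4' and can ionise with loss of configuration; three C=C bonds also rule out hydrogenation and hydrogenolysis. The real difficulty is the crowding of ring B, where the prenyl group is wedged between C1' and O3', a site that electrophilic substitution on a catechol does not reach cleanly. The key step uses the fact that C2'–C3'–C4'–C5' form a 1-alkyl-2,3-dioxygenated butadiene unit and C1'–C6' an acetylene unit whose acyl substituent is C2 of ring C, so one cycloaddition builds ring B with four of its five substituents in place and joins it to the C2–C3–C4–ring A chain. Ring D then follows from O4' and the free C5'–H, and ring C from the C2 hydroxyl and a bromide at C8a.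

## Logic of the disconnections

**24 ⇒ 23.** The O7–Si and O3'–Si bonds are cut. Both phenols stay masked to the end because the intermediates must pass an alkoxide/copper step, and silicon is chosen so that the last operation uses buffered fluoride and no acid. The gain is protective only. The demand is that one mild treatment clears a hindered and an unhindered aryl silyl ether together.

**23 ⇒ 22.** The O1–C8a bond is cut. Closing ring C at the aryl carbon leaves all four bonds of C2 untouched, so the configuration is carried through with retention, which a displacement at so electron-rich a benzylic carbon could not guarantee. The gain is an open-chain carbinol with a bromide at C8a. The forward step must arylate a hindered secondary alkoxide intramolecularly without hydrodebromination and without loss of the silyl ethers.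

**22 ⇒ 21.** The C2–H bond is cut (hydride addition to the C2 carbonyl). The stereocentre is traced to a prochiral aryl alkyl ketone, the substrate class for which catalyst-controlled transfer hydrogenation is most dependable, and everything before 22 becomes achiral. The demand is face selection on a ketone whose aryl group has an ortho substituent, with three C=C bonds and the C–Br bond left alone.

**21 ⇒ 20.** The O3'–Si bond is cut. The phenol must be capped before the alkoxide coupling, where it would compete as a nucleophile, and it is capped only now so that its free form can differentiate it from O4' earlier. The demand is silylation of a phenol flanked on both sides.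

**20 ⇒ 19.** The bond from C5' to the vinyl carbon of ring D is cut and the pyran is unfolded into the propargylic ether function on O4' of 19. C5' is the only unsubstituted position ortho to O4', so the sigmatropic cascade has a single outcome. The gain is the loss of ring D and of the fifth ring B substituent. The demand is a temperature near 140 °C without harm to the prenyl group or the silyl ether.

**19 ⇒ 17 + 18.** The O4'–C bond is cut. The O4' hydroxyl is para to the ketone, hence the more acidic, and is less hindered than O3', which lies between the prenyl group and O4'. The gain is a plain catechol. The demand is monoalkylation at O4' by a tertiary propargylic chloride.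

**17 ⇒ 16 ⇒ 15 ⇒ 14 + 9.** The two O–Si bonds of 16 are cut first, then ring B is taken apart through C1'–C2' and C5'–C6' after formal return of two hydrogens. This is the strategic cut: the crowded C1'/C2'/C3'/C4' pattern becomes the substitution pattern of an open-chain diene, and because the acyl carbon of the dienophile is C2, the same event joins the two halves of the molecule. The gain is one ring, two skeletal bonds and full convergence. The demands are:
- the acyl-bearing alkyne carbon must bond to the prenyl-bearing diene terminus;
- the dienol ether must have the geometry that allows the s-cis form;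
- the oxidant must aromatise without touching anything else.

**9 ⇒ 7 + 8.** The bond between C2 and the alkyne carbon that becomes C1' is cut. An N-methoxy-N-methylamide stops the addition at the ketone stage. The demand is a single addition and no conjugate addition of the released amine to the ynone.

**7 ⇒ 6 ⇒ 5.** The O7–Si bond and the amide C–N bond are cut. Silicon is introduced after the acid has been made, so it never meets hot formic acid. The demand is amide coupling beside a free phenol.

**5 ⇒ 1 + 2.** The C3–C4 bond is cut; C4 is the aldehyde carbon of 1, and C2 and C3 come from 2. A reductive condensation with decarboxylation gives the saturated acid directly and avoids a separate alkene reduction next to a C–Br bond. The demand is hydride transfer to the alkylidene malonate only.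

**14 ⇒ 13.** Two O–Si bonds are cut. Enolisation once on each side of the 1,2-dione can give only one constitution. The demand is Z geometry at C3=C4 and handling free of moisture and acid.

**13 ⇒ 12 ⇒ 10 + 11.** The ketal is opened and the bond between the acetyl α-carbon and the prenyl CH2 is cut. In 10 only one α-position can be deprotonated. The demand is monoalkylation, and a hydrolysis mild enough for the trisubstituted alkene.

## Other disconnections considered

**Alternative 1:** The cut runs through O1–C2 and C2–C3, so that C2 alone comes from an aldehyde and ring C is closed around it.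

- **Forward step.** 2-Ethenyl-5-(triisopropylsilyloxy)phenol A1 and 8-acetoxy-2,2-dimethyl-2H-chromene-6-carbaldehyde A2 would be condensed under a confined chiral imidodiphosphate-type Brønsted acid. The vinyl terminus would add to the aryloxycarbenium carbon and a Hantzsch-type dihydropyridine would quench the C4 cation, giving the (2R)-flavan A3. Deacetylation, conversion of O3' into a 1,1-dimethylallyl ether, a Claisen shift to C2' and desilylation would follow.
- **In favour.** Ring C and the stereocentre arise in one catalytic, metal-free event from two fragments of similar size, and no halide handle is needed.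
- **Against.** The three-component reductive sequence on a phenol/aryl aldehyde pair has no close precedent. Direct hydride transfer to the aldehyde or the oxocarbenium ion, acid-induced oligomerisation of A1 and protonation of the chromene of A2 all compete. The prenyl group must be added last, at the most hindered position of A3 and beside the stereocentre, with migration to C6' as a conceivable competitor.
- **Comparison.** On step economy this plan is the better one (about ten operations against fourteen) and it is more convergent at ring C. On mechanism the chosen plan is safer, because the stereocentre of 22 comes from an established ketone reduction and each other step belongs to a known class. On structure the chosen plan is better, because the C2' prenyl group is in place before ring B exists.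

**Alternative 2:** The cut is C4–C4a.

- **Forward step.** The aryl propargyl ether A4, which already carries the stereocentre as a benzylic and propargylic C–O bond, would be activated at its terminal alkyne by Ph3PAuNTf2. The ring A carbon para to the acetal-protected oxygen would attack in a 6-endo hydroarylation to give the (2R)-2H-chromene A5.
- **In favour.** This hydroarylation of aryl propargyl ethers is an established, mild, catalytic ring closure, at least the equal of the copper etherification of step 13 in reliability. The C3=C4 bond of A5 could be hydrogenated together with benzyl ether cleavage while no other alkene is present.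
- **Against.** The stereocentre of A4 sits at a doubly activated C–O bond on an electron-rich arene. Its installation by displacement and its exposure to a Lewis acidic gold cation both invite ionisation and loss of configuration. Attack ortho to the acetal-protected oxygen would give the regioisomeric ring A. Ring B of A5 is only 3',4'-dioxygenated, so ring D and the prenyl group would still need two successive Claisen sequences, and the acetal on O7 would call for acid at the end.
- **Comparison.** On step economy it is no shorter than the chosen plan (thirteen or fourteen operations). On structure it leaves the hard part, the ring B pattern, to the end, which the chosen plan settles in step 8. On mechanism its ring closure is equal or better, but its stereochemical integrity is less secure than the retention pathway through 22 and 23.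

**Alternative 3:** The cuts are O1–C2 and C3–C4, with an extra formyl group at C3 that is later excised.

- **Forward step.** 2-Hydroxy-4-(methoxymethoxy)benzaldehyde A6 and the ring B enal A7 would react under a chiral diarylprolinol silyl ether. The phenol would add to the iminium β-carbon, and the enamine would condense with the aryl aldehyde to give the 2H-chromene-3-carbaldehyde A8. Conjugate reduction, decarbonylation and deprotection would follow.
- **In favour.** The oxa-Michael–aldol domino is a known, metal-free, convergent reaction that sets C2 catalytically, and the fragment sizes are as even as in the chosen plan.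
- **Against.** A7 must already carry the full ring B pattern, the very problem that step 8 solves, so a separate Claisen or metalation route to it is needed. The ortho prenyl group next to the β-carbon should slow the oxa-Michael addition and weaken face selection. C2 of A8 is labile through retro-oxa-Michael opening. The formyl group costs two further steps, one a rhodium-mediated decarbonylation at high temperature, which must not touch the ring D alkene or the prenyl group. The acetal groups again require acid at the end.
- **Comparison.** On step economy it is about equal, perhaps one or two operations shorter if A7 is counted generously. On mechanism its key step is as well founded as step 8. On structure the chosen plan is clearly better, since it builds ring B, and its stereocentre is less exposed to erosion.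

Key step: step 8

## Route

**Step 1**
Reactants: 1 2-bromo-4-hydroxybenzaldehyde; 2 Meldrum's acid (2,2-dimethyl-1,3-dioxane-4,6-dione)
Product: 5 3-(2-bromo-4-hydroxyphenyl)propanoic acid, via arylidene Meldrum's acid 3 (not isolated), via benzyl Meldrum's acid 4 (not isolated)
Conditions: HCO2H/Et3N (5:2), DMF, 50 °C then 100 °C
Reagents that add atoms: none
Why: Knoevenagel condensation gives 3, formate transfers hydride to its β-carbon to give 4, and hydrolysis with decarboxylation at 100 °C leaves the saturated acid; without a transition metal the aryl bromide is inert to formate and the free phenol needs no protection.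

**Step 2**
Reactants: 5 3-(2-bromo-4-hydroxyphenyl)propanoic acid
Product: 6 3-(2-bromo-4-hydroxyphenyl)-N-methoxy-N-methylpropanamide
Conditions: MeNHOMe·HCl, EDC·HCl, HOBt, N-methylmorpholine, CH2Cl2, 0 °C to rt
Reagents that add atoms: N,O-dimethylhydroxylamine hydrochloride, CNOC.Cl
Why: Carbodiimide amide coupling through the benzotriazolyl ester; the amine is far more nucleophilic than the phenol, and any aryl ester formed would be aminolysed by the excess amine.

**Step 3**
Reactants: 6 3-(2-bromo-4-hydroxyphenyl)-N-methoxy-N-methylpropanamide
Product: 7 3-[2-bromo-4-(triisopropylsilyloxy)phenyl]-N-methoxy-N-methylpropanamide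
Conditions: TIPSCl, imidazole, DMF, rt
Reagents that add atoms: triisopropylsilyl chloride, CC(C)[Si](Cl)(C(C)C)C(C)C
Why: Standard silylation of an unhindered phenol; the bulky silyl ether should withstand the Grignard reagent, DDQ, carbonate bases and hot toluene, and is removed by fluoride at the end.

**Step 4**
Reactants: 7 3-[2-bromo-4-(triisopropylsilyloxy)phenyl]-N-methoxy-N-methylpropanamide; 8 ethynylmagnesium bromide
Product: 9 5-[2-bromo-4-(triisopropylsilyloxy)phenyl]pent-1-yn-3-one
Conditions: THF, 0 °C; then poured into 1 M HCl, 0 °C
Reagents that add atoms: none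
Why: Weinreb ketone synthesis: the magnesium chelate of the tetrahedral adduct persists until the quench, so only one ethynyl group adds; the cold acidic inverse quench protonates the liberated N,O-dimethylhydroxylamine before it can add to the ynone.

**Step 5**
Reactants: 10 3,3-dimethoxybutan-2-one; 11 prenyl bromide (1-bromo-3-methylbut-2-ene)
Product: 12 2,2-dimethoxy-7-methyloct-6-en-3-one
Conditions: LiN(iPr)2, THF, −78 °C; then 11, DMPU, −78 to −20 °C
Reagents that add atoms: none
Why: Kinetic enolate alkylation: the acetyl methyl group is the only enolisable position of 10, and the primary allylic bromide reacts by direct SN2 displacement.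

**Step 6**
Reactants: 12 2,2-dimethoxy-7-methyloct-6-en-3-one
Product: 13 7-methyloct-6-ene-2,3-dione
Conditions: 1 M HCl, THF, rt
Reagents that add atoms: water, O
Why: Acid-catalysed ketal hydrolysis; dilute aqueous acid at room temperature should leave the trisubstituted alkene unhydrated.

**Step 7**
Reactants: 13 7-methyloct-6-ene-2,3-dione
Product: 14 (3Z)-7-methyl-2,3-bis(trimethylsilyloxy)octa-1,3,6-triene
Conditions: TMSOTf, Et3N, Et2O, 0 °C to rt; filtration under argon, bulb-to-bulb distillation
Reagents that add atoms: trimethylsilyl trifluoromethanesulfonate, C[Si](C)(C)OS(=O)(=O)C(F)(F)F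
Why: Soft enolisation of a 1,2-dione, one carbonyl towards the methyl group and the other towards the methylene group, can give only this constitution; equilibrating amine/silyl triflate conditions favour the Z enol ether, with the alkyl chain cis to the silyloxy group and trans to the vinyl group.

**Step 8**
Reactants: 14 (3Z)-7-methyl-2,3-bis(trimethylsilyloxy)octa-1,3,6-triene (1.5 equiv); 9 5-[2-bromo-4-(triisopropylsilyloxy)phenyl]pent-1-yn-3-one
Product: 17 1-[3,4-dihydroxy-2-(3-methylbut-2-enyl)phenyl]-3-[2-bromo-4-(triisopropylsilyloxy)phenyl]propan-1-one, via cyclohexadiene cycloadduct 15 (not isolated), via bis(trimethylsilyl) aryl ketone 16 (not isolated)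
Conditions: PhMe, BHT (cat.), 100 °C; then DDQ (1.05 equiv), 0 °C to rt, filtration; then citric acid, MeOH, rt
Reagents that add atoms: none
Why: Thermal Diels–Alder reaction of the electron-rich bis(silyloxy)diene 14 with the electron-poor ethynyl ketone 9 gives the 1,4-cyclohexadiene 15; DDQ then abstracts hydride from the doubly allylic C5' methylene (the cation is stabilised by the C4' silyloxy group), loss of the C2' proton gives arene 16, and its aryl trimethylsilyl ethers are methanolysed under citric acid to 17 while the triisopropylsilyl ether stays. The closest known reaction type is the cycloaddition of 2,3-bis(trimethylsilyloxy)buta-1,3-diene with acetylenic ketones and esters followed by dehydrogenation to catechol derivatives. Ring B closes in an intermolecular, concerted, suprafacial [4+2] mode that forms C1'–C2' and C5'–C6' in one event, and aromatisation makes the closure irreversible. No stereocentre survives: C2' of 15 is formed racemic and is erased on aromatisation, so nothing needs control there. The selectivity required is orientational: the acyl-bearing alkyne carbon must bond to the prenyl-bearing diene terminus. The two silyloxy groups polarise the diene in opposite senses and roughly cancel, so the 1-alkyl substituent decides: it raises the HOMO coefficient at the unsubstituted CH2 terminus, which is also the less hindered one and pairs with the β-carbon of the ynone, placing the acyl group next to the prenyl group. Reactivity rests on the Z geometry of the C3=C4 enol ether, in which the alkyl chain points outward in the s-cis conformer; the E isomer cannot reach a planar s-cis form and is left behind, which is why 14 is used in excess. The isolated trisubstituted alkene, the aryl bromide and the aryl triisopropylsilyl ether are spectators, and DDQ is limited to one equivalent and filtered off as its hydroquinone before the catechol is released, so that no o-quinone forms.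

**Step 9**
Reactants: 17 1-[3,4-dihydroxy-2-(3-methylbut-2-enyl)phenyl]-3-[2-bromo-4-(triisopropylsilyloxy)phenyl]propan-1-one; 18 3-chloro-3-methylbut-1-yne
Product: 19 1-[3-hydroxy-4-(2-methylbut-3-yn-2-yloxy)-2-(3-methylbut-2-enyl)phenyl]-3-[2-bromo-4-(triisopropylsilyloxy)phenyl]propan-1-one
Conditions: K2CO3 (1.2 equiv), KI, acetone, 55 °C, argon
Reagents that add atoms: none
Why: Williamson-type O-alkylation of the more acidic phenol: O4'–H is para to the ketone and is deprotonated first, while O3' is less acidic and shielded by the prenyl group and O4', as in the known selective 4-O-alkylation of 3,4-dihydroxyaryl carbonyl compounds.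

**Step 10**
Reactants: 19 1-[3-hydroxy-4-(2-methylbut-3-yn-2-yloxy)-2-(3-methylbut-2-enyl)phenyl]-3-[2-bromo-4-(triisopropylsilyloxy)phenyl]propan-1-one
Product: 20 1-[8-hydroxy-2,2-dimethyl-7-(3-methylbut-2-enyl)-2H-chromen-6-yl]-3-[2-bromo-4-(triisopropylsilyloxy)phenyl]propan-1-one
Conditions: o-xylene, 140 °C
Reagents that add atoms: none
Why: Aromatic propargyl Claisen rearrangement to C5', the only free position ortho to O4', then enolisation, 1,5-hydrogen shift and oxa-6π electrocyclisation close ring D; the conditions are neutral, so the ortho-prenylphenol is not cyclised.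

**Step 11**
Reactants: 20 1-[8-hydroxy-2,2-dimethyl-7-(3-methylbut-2-enyl)-2H-chromen-6-yl]-3-[2-bromo-4-(triisopropylsilyloxy)phenyl]propan-1-one
Product: 21 1-[8-(tert-butyldimethylsilyloxy)-2,2-dimethyl-7-(3-methylbut-2-enyl)-2H-chromen-6-yl]-3-[2-bromo-4-(triisopropylsilyloxy)phenyl]propan-1-one
Conditions: TBSCl, imidazole, DMAP (cat.), DMF, 40 °C
Reagents that add atoms: tert-butyldimethylsilyl chloride, CC(C)(C)[Si](C)(C)Cl
Why: Silylation of the remaining phenol; its flanking substituents slow the reaction but afterwards shield the silyl ether from carbonate in step 13.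

**Step 12**
Reactants: 21 1-[8-(tert-butyldimethylsilyloxy)-2,2-dimethyl-7-(3-methylbut-2-enyl)-2H-chromen-6-yl]-3-[2-bromo-4-(triisopropylsilyloxy)phenyl]propan-1-one
Product: 22 (1R)-1-[8-(tert-butyldimethylsilyloxy)-2,2-dimethyl-7-(3-methylbut-2-enyl)-2H-chromen-6-yl]-3-[2-bromo-4-(triisopropylsilyloxy)phenyl]propan-1-ol
Conditions: RuCl[(R,R)-TsDPEN](p-cymene) (2 mol %), HCO2H/Et3N (5:2), DMF, 40 °C
Reagents that add atoms: none
Why: Noyori–Ikariya asymmetric transfer hydrogenation of an aryl alkyl ketone: in the six-membered hydride/proton transfer the aryl group lies under the η6-arene (CH/π contact), so the (R,R) catalyst should deliver hydride to the face that gives the R carbinol, as it does for acetophenone; the ruthenium hydride does not reduce isolated or styrenic alkenes or the C–Br bond.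

**Step 13**
Reactants: 22 (1R)-1-[8-(tert-butyldimethylsilyloxy)-2,2-dimethyl-7-(3-methylbut-2-enyl)-2H-chromen-6-yl]-3-[2-bromo-4-(triisopropylsilyloxy)phenyl]propan-1-ol
Product: 23 tert-butyl-{[2,2-dimethyl-7-(3-methylbut-2-enyl)-6-[(2R)-7-(triisopropylsilyloxy)-3,4-dihydro-2H-chromen-2-yl]-2H-chromen-8-yl]oxy}dimethylsilane
Conditions: CuI (10 mol %), 3,4,7,8-tetramethyl-1,10-phenanthroline (20 mol %), Cs2CO3, PhMe, 100 °C
Reagents that add atoms: none
Why: Ullmann-type intramolecular C–O coupling: the copper catalyst activates the C8a–Br bond and the secondary alkoxide is arylated, closing the six-membered ring C; no bond to C2 is broken, so the R configuration is retained.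

**Step 14**
Reactants: 23 tert-butyl-{[2,2-dimethyl-7-(3-methylbut-2-enyl)-6-[(2R)-7-(triisopropylsilyloxy)-3,4-dihydro-2H-chromen-2-yl]-2H-chromen-8-yl]oxy}dimethylsilane
Product: 24 (2R)-2-[8-hydroxy-2,2-dimethyl-7-(3-methylbut-2-enyl)-2H-chromen-6-yl]-3,4-dihydro-2H-chromen-7-ol
Conditions: TBAF, AcOH, THF, 0 °C to rt
Reagents that add atoms: none
Why: Fluoride-induced cleavage of both aryl silyl ethers; the acetic acid buffer keeps the medium near neutral, so the prenyl/phenol pair, the chromene and the benzylic C2–O1 bond meet neither acid nor strong base.

## Compound list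

1 | 2-bromo-4-hydroxybenzaldehyde | O=Cc1ccc(O)cc1Br | starting material
2 | Meldrum's acid (2,2-dimethyl-1,3-dioxane-4,6-dione) | CC1(C)OC(=O)CC(=O)O1 | starting material
3 | 5-[(2-bromo-4-hydroxyphenyl)methylidene]-2,2-dimethyl-1,3-dioxane-4,6-dione | CC1(C)OC(=O)C(=Cc2ccc(O)cc2Br)C(=O)O1 | intermediate
4 | 5-[(2-bromo-4-hydroxyphenyl)methyl]-2,2-dimethyl-1,3-dioxane-4,6-dione | CC1(C)OC(=O)C(Cc2ccc(O)cc2Br)C(=O)O1 | intermediate
5 | 3-(2-bromo-4-hydroxyphenyl)propanoic acid | OC(=O)CCc1ccc(O)cc1Br | intermediate
6 | 3-(2-bromo-4-hydroxyphenyl)-N-methoxy-N-methylpropanamide | CON(C)C(=O)CCc1ccc(O)cc1Br | intermediate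
7 | 3-[2-bromo-4-(triisopropylsilyloxy)phenyl]-N-methoxy-N-methylpropanamide | CON(C)C(=O)CCc1ccc(O[Si](C(C)C)(C(C)C)C(C)C)cc1Br | intermediate
8 | ethynylmagnesium bromide | C#C[Mg]Br | starting material
9 | 5-[2-bromo-4-(triisopropylsilyloxy)phenyl]pent-1-yn-3-one | C#CC(=O)CCc1ccc(O[Si](C(C)C)(C(C)C)C(C)C)cc1Br | intermediate
10 | 3,3-dimethoxybutan-2-one | CC(=O)C(C)(OC)OC | starting material
11 | prenyl bromide (1-bromo-3-methylbut-2-ene) | CC(C)=CCBr | starting material
12 | 2,2-dimethoxy-7-methyloct-6-en-3-one | CC(C)=CCCC(=O)C(C)(OC)OC | intermediate
13 | 7-methyloct-6-ene-2,3-dione | CC(C)=CCCC(=O)C(C)=O | intermediate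
14 | (3Z)-7-methyl-2,3-bis(trimethylsilyloxy)octa-1,3,6-triene | C=C(O[Si](C)(C)C)/C(O[Si](C)(C)C)=C/CC=C(C)C | intermediate
15 | 1-[6-(3-methylbut-2-enyl)-4,5-bis(trimethylsilyloxy)cyclohexa-1,4-dien-1-yl]-3-[2-bromo-4-(triisopropylsilyloxy)phenyl]propan-1-one (racemic at ring C6) | CC(C)=CCC1C(C(=O)CCc2ccc(O[Si](C(C)C)(C(C)C)C(C)C)cc2Br)=CCC(O[Si](C)(C)C)=C1O[Si](C)(C)C | intermediate
16 | 1-[2-(3-methylbut-2-enyl)-3,4-bis(trimethylsilyloxy)phenyl]-3-[2-bromo-4-(triisopropylsilyloxy)phenyl]propan-1-one | CC(C)=CCc1c(C(=O)CCc2ccc(O[Si](C(C)C)(C(C)C)C(C)C)cc2Br)ccc(O[Si](C)(C)C)c1O[Si](C)(C)C | intermediate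
17 | 1-[3,4-dihydroxy-2-(3-methylbut-2-enyl)phenyl]-3-[2-bromo-4-(triisopropylsilyloxy)phenyl]propan-1-one | CC(C)=CCc1c(C(=O)CCc2ccc(O[Si](C(C)C)(C(C)C)C(C)C)cc2Br)ccc(O)c1O | intermediate
18 | 3-chloro-3-methylbut-1-yne | C#CC(C)(C)Cl | starting material
19 | 1-[3-hydroxy-4-(2-methylbut-3-yn-2-yloxy)-2-(3-methylbut-2-enyl)phenyl]-3-[2-bromo-4-(triisopropylsilyloxy)phenyl]propan-1-one | CC(C)=CCc1c(C(=O)CCc2ccc(O[Si](C(C)C)(C(C)C)C(C)C)cc2Br)ccc(OC(C)(C)C#C)c1O | intermediate
20 | 1-[8-hydroxy-2,2-dimethyl-7-(3-methylbut-2-enyl)-2H-chromen-6-yl]-3-[2-bromo-4-(triisopropylsilyloxy)phenyl]propan-1-one | CC(C)=CCc1c(C(=O)CCc2ccc(O[Si](C(C)C)(C(C)C)C(C)C)cc2Br)cc2c(c1O)OC(C)(C)C=C2 | intermediate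
21 | 1-[8-(tert-butyldimethylsilyloxy)-2,2-dimethyl-7-(3-methylbut-2-enyl)-2H-chromen-6-yl]-3-[2-bromo-4-(triisopropylsilyloxy)phenyl]propan-1-one | CC(C)=CCc1c(C(=O)CCc2ccc(O[Si](C(C)C)(C(C)C)C(C)C)cc2Br)cc2c(c1O[Si](C)(C)C(C)(C)C)OC(C)(C)C=C2 | intermediate
22 | (1R)-1-[8-(tert-butyldimethylsilyloxy)-2,2-dimethyl-7-(3-methylbut-2-enyl)-2H-chromen-6-yl]-3-[2-bromo-4-(triisopropylsilyloxy)phenyl]propan-1-ol | CC(C)=CCc1c([C@H](O)CCc2ccc(O[Si](C(C)C)(C(C)C)C(C)C)cc2Br)cc2c(c1O[Si](C)(C)C(C)(C)C)OC(C)(C)C=C2 | intermediate
23 | tert-butyl-{[2,2-dimethyl-7-(3-methylbut-2-enyl)-6-[(2R)-7-(triisopropylsilyloxy)-3,4-dihydro-2H-chromen-2-yl]-2H-chromen-8-yl]oxy}dimethylsilane | CC(C)=CCc1c([C@H]2CCc3ccc(O[Si](C(C)C)(C(C)C)C(C)C)cc3O2)cc2c(c1O[Si](C)(C)C(C)(C)C)OC(C)(C)C=C2 | intermediate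
24 | (2R)-2-[8-hydroxy-2,2-dimethyl-7-(3-methylbut-2-enyl)-2H-chromen-6-yl]-3,4-dihydro-2H-chromen-7-ol | CC(C)=CCc1c([C@H]2CCc3ccc(O)cc3O2)cc2c(c1O)OC(C)(C)C=C2 | target

## Step count and least certain steps

Total: 14 steps. Longest linear sequence: 11 steps (steps 1–4 and 8–14); the diene branch (steps 5–7) joins at step 8.

**Step 8 (key step).**
- Most likely failure: the cycloaddition takes the opposite orientation, or stalls. The C3 silyloxy group pushes electron density towards the prenyl-bearing terminus and so works against the alkyl group. In addition, any E dienol ether from step 7 cannot adopt the s-cis form, and the diene is lost by hydrolysis or proton-catalysed isomerisation if traces of acid are present.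
- Fallback: it sets out from 9 and returns at 20. Compound 9 is heated with commercial 2,3-bis(trimethylsilyloxy)buta-1,3-diene, which is symmetrical and raises no orientation question, to give the cyclohexadiene adduct F1. DDQ converts F1 into the bis(trimethylsilyl) aryl ketone F2, and citric acid in methanol releases the catechol ketone F3. Alkylation of O4' as in step 9 gives the propargylic ether F4, and thermolysis as in step 10 gives the chromenol F5. Tsuji–Trost etherification of F5 with tert-butyl 2-methylbut-3-en-2-yl carbonate and Pd(PPh3)4 gives the 1,1-dimethylallyl ether F6. Its aromatic Claisen rearrangement in xylene at 130 °C should carry the allyl unit, with inversion, to C2', the only free position ortho to O3', giving 20. The price is three more steps and a possible minor shift to C6'.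

**Step 9.**
- Most likely failure: loss of site control, with alkylation at O3' or at both oxygens, or slow substitution with elimination of hydrogen chloride from the tertiary chloride.
- Fallback: it sets out from 17 and returns at 21. The two oxygens are differentiated by their rate of desilylation instead of their rate of alkylation. Both phenols are silylated (TBSCl, imidazole) to the bis(tert-butyldimethylsilyl) ether F7. The O4' silyl ether, para to the ketone and therefore the better leaving group, is cleaved selectively (K2CO3, MeOH, 0 °C) to the 4'-phenol F8. F8 has one free phenol and is propargylated with 18 to the ether F9, and thermolysis as in step 10 gives 21. A silyl shift between the neighbouring oxygens would not change the outcome, since the para-acyl phenoxide is the more stable anion.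

**Step 12.**
- Most likely failure: slow hydride transfer or poor facial selectivity. The ortho prenyl group twists the aryl ring out of the carbonyl plane and weakens the aryl/arene contact that distinguishes the two faces.
- Fallback: it sets out from 21 and returns at 22. A Corey–Bakshi–Shibata reduction with (S)-2-methyl-CBS-oxazaborolidine and catecholborane in toluene at −78 °C is used instead. Here a Lewis-acid-bound ketone receives hydride from boron, and face selection rests on the size difference between the aryl group and the CH2 chain. The R carbinol is again expected, and catecholborane at low temperature should not hydroborate the alkenes. No new compound is made.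

**Step 13.**
- Most likely failure: hydrodebromination, or cleavage of an aryl silyl ether by carbonate or alkoxide at 100 °C followed by intermolecular phenoxide coupling; the alkoxide next to the crowded ring B may also couple slowly.
- Fallback: it sets out from 21 and returns at 23. The ring is closed at C2 instead of C8a. Compound 21 is reduced as in step 12 but with RuCl[(S,S)-TsDPEN](p-cymene) to the (1S)-carbinol F10. Miyaura borylation (PdCl2(dppf), B2pin2, KOAc, dioxane, 80 °C) gives the pinacol boronate F11, and NaBO3 in aqueous THF gives the C8a phenol F12. Mitsunobu cyclisation (PPh3, DIAD, THF, 0 °C) then forms O1–C2 with inversion, giving the R-configured 23. The risk moves to partial ionisation at the electron-rich benzylic carbon.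

## Further compounds

F1 | step 8 | 1-[4,5-bis(trimethylsilyloxy)cyclohexa-1,4-dien-1-yl]-3-[2-bromo-4-(triisopropylsilyloxy)phenyl]propan-1-one | O=C(CCc1ccc(O[Si](C(C)C)(C(C)C)C(C)C)cc1Br)C1=CCC(O[Si](C)(C)C)=C(O[Si](C)(C)C)C1
F2 | step 8 | 1-[3,4-bis(trimethylsilyloxy)phenyl]-3-[2-bromo-4-(triisopropylsilyloxy)phenyl]propan-1-one | O=C(CCc1ccc(O[Si](C(C)C)(C(C)C)C(C)C)cc1Br)c1ccc(O[Si](C)(C)C)c(O[Si](C)(C)C)c1
F3 | step 8 | 1-(3,4-dihydroxyphenyl)-3-[2-bromo-4-(triisopropylsilyloxy)phenyl]propan-1-one | O=C(CCc1ccc(O[Si](C(C)C)(C(C)C)C(C)C)cc1Br)c1ccc(O)c(O)c1
F4 | step 8 | 1-[3-hydroxy-4-(2-methylbut-3-yn-2-yloxy)phenyl]-3-[2-bromo-4-(triisopropylsilyloxy)phenyl]propan-1-one | O=C(CCc1ccc(O[Si](C(C)C)(C(C)C)C(C)C)cc1Br)c1ccc(OC(C)(C)C#C)c(O)c1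
F5 | step 8 | 1-(8-hydroxy-2,2-dimethyl-2H-chromen-6-yl)-3-[2-bromo-4-(triisopropylsilyloxy)phenyl]propan-1-one | O=C(CCc1ccc(O[Si](C(C)C)(C(C)C)C(C)C)cc1Br)c1cc(O)c2OC(C)(C)C=Cc2c1
F6 | step 8 | 1-[2,2-dimethyl-8-(2-methylbut-3-en-2-yloxy)-2H-chromen-6-yl]-3-[2-bromo-4-(triisopropylsilyloxy)phenyl]propan-1-one | O=C(CCc1ccc(O[Si](C(C)C)(C(C)C)C(C)C)cc1Br)c1cc(OC(C)(C)C=C)c2OC(C)(C)C=Cc2c1
F7 | step 9 | 1-[3,4-bis(tert-butyldimethylsilyloxy)-2-(3-methylbut-2-enyl)phenyl]-3-[2-bromo-4-(triisopropylsilyloxy)phenyl]propan-1-one | CC(C)=CCc1c(C(=O)CCc2ccc(O[Si](C(C)C)(C(C)C)C(C)C)cc2Br)ccc(O[Si](C)(C)C(C)(C)C)c1O[Si](C)(C)C(C)(C)C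
F8 | step 9 | 1-[3-(tert-butyldimethylsilyloxy)-4-hydroxy-2-(3-methylbut-2-enyl)phenyl]-3-[2-bromo-4-(triisopropylsilyloxy)phenyl]propan-1-one | CC(C)=CCc1c(C(=O)CCc2ccc(O[Si](C(C)C)(C(C)C)C(C)C)cc2Br)ccc(O)c1O[Si](C)(C)C(C)(C)C
F9 | step 9 | 1-[3-(tert-butyldimethylsilyloxy)-4-(2-methylbut-3-yn-2-yloxy)-2-(3-methylbut-2-enyl)phenyl]-3-[2-bromo-4-(triisopropylsilyloxy)phenyl]propan-1-one | CC(C)=CCc1c(C(=O)CCc2ccc(O[Si](C(C)C)(C(C)C)C(C)C)cc2Br)ccc(OC(C)(C)C#C)c1O[Si](C)(C)C(C)(C)C
F0 | step 12 | none | none
F10 | step 13 | (1S)-1-[8-(tert-butyldimethylsilyloxy)-2,2-dimethyl-7-(3-methylbut-2-enyl)-2H-chromen-6-yl]-3-[2-bromo-4-(triisopropylsilyloxy)phenyl]propan-1-ol | CC(C)=CCc1c([C@@H](O)CCc2ccc(O[Si](C(C)C)(C(C)C)C(C)C)cc2Br)cc2c(c1O[Si](C)(C)C(C)(C)C)OC(C)(C)C=C2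
F11 | step 13 | (1S)-1-[8-(tert-butyldimethylsilyloxy)-2,2-dimethyl-7-(3-methylbut-2-enyl)-2H-chromen-6-yl]-3-[2-(4,4,5,5-tetramethyl-1,3,2-dioxaborolan-2-yl)-4-(triisopropylsilyloxy)phenyl]propan-1-ol | CC(C)=CCc1c([C@@H](O)CCc2ccc(O[Si](C(C)C)(C(C)C)C(C)C)cc2B3OC(C)(C)C(C)(C)O3)cc2c(c1O[Si](C)(C)C(C)(C)C)OC(C)(C)C=C2
F12 | step 13 | 2-{(3S)-3-[8-(tert-butyldimethylsilyloxy)-2,2-dimethyl-7-(3-methylbut-2-enyl)-2H-chromen-6-yl]-3-hydroxypropyl}-5-(triisopropylsilyloxy)phenol | CC(C)=CCc1c([C@@H](O)CCc2ccc(O[Si](C(C)C)(C(C)C)C(C)C)cc2O)cc2c(c1O[Si](C)(C)C(C)(C)C)OC(C)(C)C=C2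
A1 | alternative 1 | 2-ethenyl-5-(triisopropylsilyloxy)phenol | C=Cc1ccc(O[Si](C(C)C)(C(C)C)C(C)C)cc1O
A2 | alternative 1 | 8-acetoxy-2,2-dimethyl-2H-chromene-6-carbaldehyde (6-formyl-2,2-dimethyl-2H-chromen-8-yl acetate) | CC(=O)Oc1cc(C=O)cc2c1OC(C)(C)C=C2
A3 | alternative 1 | 2,2-dimethyl-6-[(2R)-7-(triisopropylsilyloxy)-3,4-dihydro-2H-chromen-2-yl]-2H-chromen-8-yl acetate | CC(=O)Oc1cc([C@H]2CCc3ccc(O[Si](C(C)C)(C(C)C)C(C)C)cc3O2)cc2c1OC(C)(C)C=C2
A4 | alternative 2 | [2-(benzyloxy)-5-{1-[3-(methoxymethoxy)phenoxy]prop-2-yn-1-yl}phenoxy](tert-butyl)dimethylsilane, carbinol carbon configured as C2 of the target | CC(C)(C)[Si](C)(C)Oc1cc(ccc1OCc1ccccc1)[C@H](Oc1cccc(OCOC)c1)C#C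
A5 | alternative 2 | (2R)-2-[4-(benzyloxy)-3-(tert-butyldimethylsilyloxy)phenyl]-7-(methoxymethoxy)-2H-chromene | CC(C)(C)[Si](C)(C)Oc1cc(ccc1OCc1ccccc1)[C@H]1C=Cc2ccc(OCOC)cc2O1
A6 | alternative 3 | 2-hydroxy-4-(methoxymethoxy)benzaldehyde | COCOc1ccc(C=O)c(O)c1
A7 | alternative 3 | (2E)-3-[8-(methoxymethoxy)-2,2-dimethyl-7-(3-methylbut-2-enyl)-2H-chromen-6-yl]prop-2-enal | CC(C)=CCc1c(/C=C/C=O)cc2c(c1OCOC)OC(C)(C)C=C2
A8 | alternative 3 | 7-(methoxymethoxy)-2-[8-(methoxymethoxy)-2,2-dimethyl-7-(3-methylbut-2-enyl)-2H-chromen-6-yl]-2H-chromene-3-carbaldehyde, C2 configured as in the target | CC(C)=CCc1c([C@H]2C(C=O)=Cc3ccc(OCOC)cc3O2)cc2c(c1OCOC)OC(C)(C)C=C2
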